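The cyclohexane core (C1 = CH bearing the acyloxypropyl chain, C2 = alkylidene carbon, C3, C4 = CH2, C5 = carbinol carbon, C6 = quaternary carbon) is cut at C1–C6 and C4–C5. A catalytic asymmetric inverse-electron-demand [4+2] joins a 2-acetyl-1,3-diene (C1–C4, decanoate chain in place) with the (E)-silyl enol ether of the C20 polyprenyl methyl ketone (C5=C6). It closes the ring and sets all three contiguous stereocentres, exploiting the vicinal fully substituted C5(O)/C6 pair as an enol ether and the C2 substituent as an activating acetyl group. The enol ether geometry, fixed by conjugate reduction of an s-trans enone, tells methyl from chain at C6. One-carbon homologation of the acetyl group then gives the enal.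

Key step: step 8

Assumption: the route is written for whichever hand of the oxazaborolidinium catalyst leads from diene 13 to 14; the two antipodes are equally accessible.

Step 1
Reactants: 1 but-3-yn-2-ol (racemic); 2 (2E,6E)-farnesyl bromide
Product: 4 (3E,6E,10E)-3,7,11,15-tetramethylhexadeca-3,6,10,14-tetraen-2-ol (racemic), via alkenylalane 3 (not isolated)
Conditions: Me3Al, Cp2ZrCl2 (cat.), CH2Cl2, 0 °C to rt; then 2, Pd(PPh3)4 (cat.), THF, rt; aqueous work-up
Reagents that add atoms: trimethylaluminium, C[Al](C)C
Why: Zirconium-catalysed syn-carboalumination puts methyl on the internal alkyne carbon and aluminium on the terminus, and the alkenylalane then couples with the allylic bromide at its primary carbon under zerovalent palladium catalysis with retention of all alkene geometries (Negishi-type alkenyl–allyl coupling), which should give the (3E) skipped diene.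

Step 2
Reactants: 4 (3E,6E,10E)-3,7,11,15-tetramethylhexadeca-3,6,10,14-tetraen-2-ol
Product: 5 (3E,6E,10E)-3,7,11,15-tetramethylhexadeca-3,6,10,14-tetraen-2-one
Conditions: activated MnO2, CH2Cl2, rt
Reagents that add atoms: none
Why: Activated MnO2 should oxidise the secondary allylic alcohol to the conjugated ketone and leave the isolated trisubstituted alkenes untouched (allylic oxidation).

Step 3
Reactants: 5 (3E,6E,10E)-3,7,11,15-tetramethylhexadeca-3,6,10,14-tetraen-2-one
Product: 7 trimethyl{[(2E,6E,10E)-3,7,11,15-tetramethylhexadeca-2,6,10,14-tetraen-2-yl]oxy}silane, via lithium (2E)-enolate 6 (not isolated)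
Conditions: Li[BH(CH(CH3)CH2CH3)3] (L-Selectride), THF, −78 °C; then Me3SiCl, Et3N, −78 to 0 °C
Reagents that add atoms: chlorotrimethylsilane, C[Si](C)(C)Cl
Why: Conjugate hydride addition to the α-methyl enone, which should react from its preferred s-trans conformer, gives the enolate with oxygen cis to the α-methyl group, and O-silylation keeps this (2E) geometry (reductive enolate silylation); no stereocentre is formed, but the double-bond geometry that later defines C6 is.

Step 4
Reactants: 8 pent-4-yn-1-ol; 9 decanoyl chloride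
Product: 10 pent-4-yn-1-yl decanoate
Conditions: Et3N, DMAP (cat.), CH2Cl2, 0 °C to rt
Reagents that add atoms: none
Why: Acylation of the primary alcohol by the acid chloride under nucleophilic catalysis (esterification) installs the decanoate at the outset, so no protecting group is needed.

Step 5
Reactants: 10 pent-4-yn-1-yl decanoate
Product: 11 6-oxohept-4-yn-1-yl decanoate
Conditions: AcCl, PdCl2(PPh3)2 (cat.), CuI (cat.), Et3N, THF, rt
Reagents that add atoms: acetyl chloride, CC(=O)Cl
Why: Palladium/copper-catalysed coupling of the terminal alkyne with the acid chloride (acyl Sonogashira coupling) should give the ynone under conditions that spare the ester.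

Step 6
Reactants: 11 6-oxohept-4-yn-1-yl decanoate
Product: 12 (4E)-6-oxo-5-(tributylstannyl)hept-4-en-1-yl decanoate
Conditions: Bu3SnH, Pd(PPh3)4 (cat.), THF, 0 °C
Reagents that add atoms: tributyltin hydride, CCCC[SnH](CCCC)CCCC
Why: Zerovalent-palladium-catalysed syn-hydrostannation of an ynone delivers tin to the carbon α to the ketone and hydrogen to the β-carbon, so the chain should end up cis to the acetyl group.

Step 7
Reactants: 12 (4E)-6-oxo-5-(tributylstannyl)hept-4-en-1-yl decanoate
Product: 13 (4Z)-5-acetylhepta-4,6-dien-1-yl decanoate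
Conditions: CH2=CHBr, Pd(PPh3)4 (cat.), CuI (cat.), CsF, DMF, 40 °C; product kept cold in solution and used directly
Reagents that add atoms: vinyl bromide, C=CBr
Why: Stille coupling proceeds with retention at the alkenyl–tin carbon, so the vinyl group should sit cis to the alkene hydrogen and the chain take the outside position of the 2-acetyl-1,3-diene; CuI and fluoride speed transmetalation of the hindered stannane.

Step 8
Reactants: 7 trimethyl{[(2E,6E,10E)-3,7,11,15-tetramethylhexadeca-2,6,10,14-tetraen-2-yl]oxy}silane; 13 (4Z)-5-acetylhepta-4,6-dien-1-yl decanoate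
Product: 14 3-[(1S,5S,6S)-2-acetyl-5,6-dimethyl-5-(trimethylsilyloxy)-6-[(3E,7E)-4,8,12-trimethyltrideca-3,7,11-trien-1-yl]cyclohex-2-en-1-yl]propyl decanoate
Conditions: catalyst (20 mol%, one antipode, selected to give 14) from 3,3-diphenyl-1-(2-methylphenyl)tetrahydro-1H,3H-pyrrolo[1,2-c][1,3,2]oxazaborole and HN(SO2CF3)2, Ph3PO (20 mol%), CH2Cl2, −78 to −40 °C
Reagents that add atoms: none
Why: Proposed new method: the chiral oxazaborolidinium ion should bind the acetyl oxygen of 13 and lower the LUMO of the cross-conjugated 2-acyl-diene, so that the nucleophilic C6 of enol ether 7 adds to C1 and the boron-bound dienolate closes through its γ-carbon C4 onto the silyloxocarbenium carbon C5 in one highly asynchronous [4+2] event with the silyl group staying on the C5 oxygen; the closest known reaction types are the oxazaborolidinium-catalysed Mukaiyama–Michael addition of silyl enol ethers to enones and Lewis acid-promoted inverse-electron-demand Diels–Alder (Mukaiyama–Michael–aldol) annulations of silyl enol ethers with electron-poor dienes. The six-membered carbocycle closes in a 6-(enolendo)-exo-trig vinylogous Mukaiyama aldol mode, which should win over α-closure to a cyclobutane and over reversible O-closure to a dihydropyran ketal. The C5/C6 relationship (oxygen cis to the C6 methyl) is carried over suprafacially from the (2E) geometry of 7, because closure of the tight ion pair is expected to be faster than rotation about C5–C6. The C1/C6 relationship should come from the endo orientation of the silyloxy group, with the long chain exo and the C1 chain outside on the (Z)-diene, which places the C1 chain, the C6 methyl and the C5 oxygen on one face. The absolute configuration is set by the catalyst shielding one face of C1, and Ph3PO suppresses racemic silylium catalysis. Regioselectivity (C6 to C1, C4 to C5) follows from the polarity of the partners, and C1, which becomes the γ-carbon of the enal, could be corrected later by equilibration if endo/exo control is incomplete.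

Step 9
Reactants: 14 3-[(1S,5S,6S)-2-acetyl-5,6-dimethyl-5-(trimethylsilyloxy)-6-[(3E,7E)-4,8,12-trimethyltrideca-3,7,11-trien-1-yl]cyclohex-2-en-1-yl]propyl decanoate
Product: 16 3-[(1R,2Z,5S,6S)-5-hydroxy-5,6-dimethyl-2-(1-oxopropan-2-ylidene)-6-[(3E,7E)-4,8,12-trimethyltrideca-3,7,11-trien-1-yl]cyclohexyl]propyl decanoate (target), via 1-methoxydiene 15 (not isolated)
Conditions: [Ph3PCH2OCH3]Cl, KN(SiMe3)2, THF, 0 °C to rt; then 1 M HCl (aq), THF, 0 °C to rt
Reagents that add atoms: (methoxymethyl)triphenylphosphonium chloride, COC[P+](c1ccccc1)(c1ccccc1)c1ccccc1.[Cl-]; water, O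
Why: Wittig methoxymethylenation of the methyl ketone gives a 1-methoxy-1,3-diene, and acid hydrolysis with protonation at ring carbon C3 should move the double bond to the exocyclic C2 position, release the aldehyde and cleave the silyl ether; the (Z)-enal, with the small formyl group syn to the substituted C1, is the expected thermodynamic isomer under these equilibrating conditions.

Compound list
1 | but-3-yn-2-ol (racemic) | CC(O)C#C | starting material
2 | (2E,6E)-farnesyl bromide, (2E,6E)-1-bromo-3,7,11-trimethyldodeca-2,6,10-triene | BrC/C=C(\C)CC/C=C(\C)CCC=C(C)C | starting material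
3 | [(1E)-3-(dimethylaluminiooxy)-2-methylbut-1-en-1-yl]dimethylaluminium (alkenylalane) | C[Al](C)/C=C(\C)C(C)O[Al](C)C | intermediate
4 | (3E,6E,10E)-3,7,11,15-tetramethylhexadeca-3,6,10,14-tetraen-2-ol (racemic) | CC(O)/C(C)=C/C/C=C(\C)CC/C=C(\C)CCC=C(C)C | intermediate
5 | (3E,6E,10E)-3,7,11,15-tetramethylhexadeca-3,6,10,14-tetraen-2-one | CC(=O)/C(C)=C/C/C=C(\C)CC/C=C(\C)CCC=C(C)C | intermediate
6 | lithium (2E,6E,10E)-3,7,11,15-tetramethylhexadeca-2,6,10,14-tetraen-2-olate | C/C(O[Li])=C(/C)CC/C=C(\C)CC/C=C(\C)CCC=C(C)C | intermediate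
7 | trimethyl{[(2E,6E,10E)-3,7,11,15-tetramethylhexadeca-2,6,10,14-tetraen-2-yl]oxy}silane | C/C(O[Si](C)(C)C)=C(/C)CC/C=C(\C)CC/C=C(\C)CCC=C(C)C | intermediate
8 | pent-4-yn-1-ol | OCCCC#C | starting material
9 | decanoyl chloride | CCCCCCCCCC(=O)Cl | starting material
10 | pent-4-yn-1-yl decanoate | CCCCCCCCCC(=O)OCCCC#C | intermediate
11 | 6-oxohept-4-yn-1-yl decanoate | CCCCCCCCCC(=O)OCCCC#CC(C)=O | intermediate
12 | (4E)-6-oxo-5-(tributylstannyl)hept-4-en-1-yl decanoate | CCCCCCCCCC(=O)OCCC/C=C(/[Sn](CCCC)(CCCC)CCCC)C(C)=O | intermediate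
13 | (4Z)-5-acetylhepta-4,6-dien-1-yl decanoate | CCCCCCCCCC(=O)OCCC/C=C(/C=C)C(C)=O | intermediate
14 | 3-[(1S,5S,6S)-2-acetyl-5,6-dimethyl-5-(trimethylsilyloxy)-6-[(3E,7E)-4,8,12-trimethyltrideca-3,7,11-trien-1-yl]cyclohex-2-en-1-yl]propyl decanoate | CCCCCCCCCC(=O)OCCC[C@@H]1C(C(C)=O)=CC[C@](C)(O[Si](C)(C)C)[C@@]1(C)CC/C=C(\C)CC/C=C(\C)CCC=C(C)C | intermediate
15 | 3-[(1R,5S,6S)-2-(1-methoxyprop-1-en-2-yl)-5,6-dimethyl-5-(trimethylsilyloxy)-6-[(3E,7E)-4,8,12-trimethyltrideca-3,7,11-trien-1-yl]cyclohex-2-en-1-yl]propyl decanoate (enol ether E/Z mixture) | CCCCCCCCCC(=O)OCCC[C@@H]1C(C(C)=COC)=CC[C@](C)(O[Si](C)(C)C)[C@@]1(C)CC/C=C(\C)CC/C=C(\C)CCC=C(C)C | intermediate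
16 | 3-[(1R,2Z,5S,6S)-5-hydroxy-5,6-dimethyl-2-(1-oxopropan-2-ylidene)-6-[(3E,7E)-4,8,12-trimethyltrideca-3,7,11-trien-1-yl]cyclohexyl]propyl decanoate | CCCCCCCCCC(=O)OCCC[C@@H]1/C(=C(/C)C=O)CC[C@](C)(O)[C@@]1(C)CC/C=C(\C)CC/C=C(\C)CCC=C(C)C | target

Total step count: 9. Longest linear sequence: 6 steps (steps 4, 5, 6, 7, 8, 9).

Steps most likely to fail

Step 8. The catalyst may discriminate poorly between the two faces of this acyclic α-branched enone, and the zwitterion may be captured at oxygen instead of carbon. The fallback sets out from 7 and 13. The annulation is promoted by the achiral Lewis acid Me2AlCl (CH2Cl2, −78 °C), an ordinary Lewis acid-promoted inverse-electron-demand Diels–Alder (Mukaiyama–Michael–aldol) reaction. It would give the racemate, that is 14 together with ent-14 F1. The enantiomers are separated by preparative chromatography on a chiral stationary phase (cellulose tris(3,5-dimethylphenylcarbamate)), and the route is rejoined at 14.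

Step 3. Hydride may add 1,2 to the β-substituted enone, and the enolate geometry may erode before silylation. The fallback sets out from 5 and gives up geometric control in favour of separation. Conjugate reduction with hydrolytic work-up (Et3SiH, RhCl(PPh3)3 cat.; then K2CO3, MeOH) would give the saturated ketone F2. Thermodynamic silylation (Me3SiCl, NaI, Et3N, MeCN) would then give 7 mixed with the (2Z)-silyl enol ether F3. The mixture is taken through step 8, where the (2Z) isomer should lead to the C6-epimer of 14 F4. This diastereomer is removed by chromatography, and the route is rejoined at 14.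

Step 9. The basic ylide may enolise the hindered conjugated methyl ketone instead of adding to it. The fallback sets out from 14. Corey–Chaykovsky methylenation of the ketone (Me3S+ I−, KN(SiMe3)2, THF, −10 °C) would give the vinyl oxirane F5. Meinwald rearrangement with MgBr2·OEt2 (CH2Cl2, −20 °C) would give the β,γ-unsaturated α-methyl aldehyde F6. Conjugation with DBU, followed by dilute aqueous HCl in THF to cleave the silyl ether, returns to 16.

Further compounds
F1 | step 8 | ent-14, 3-[(1R,5R,6R)-2-acetyl-5,6-dimethyl-5-(trimethylsilyloxy)-6-[(3E,7E)-4,8,12-trimethyltrideca-3,7,11-trien-1-yl]cyclohex-2-en-1-yl]propyl decanoate | CCCCCCCCCC(=O)OCCC[C@H]1C(C(C)=O)=CC[C@@](C)(O[Si](C)(C)C)[C@]1(C)CC/C=C(\C)CC/C=C(\C)CCC=C(C)C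
F2 | step 3 | (6E,10E)-3,7,11,15-tetramethylhexadeca-6,10,14-trien-2-one (racemic) | CC(=O)C(C)CC/C=C(\C)CC/C=C(\C)CCC=C(C)C
F3 | step 3 | trimethyl{[(2Z,6E,10E)-3,7,11,15-tetramethylhexadeca-2,6,10,14-tetraen-2-yl]oxy}silane | C/C(O[Si](C)(C)C)=C(\C)CC/C=C(\C)CC/C=C(\C)CCC=C(C)C
F4 | step 3 | C6-epimer of 14, 3-[(1S,5S,6R)-2-acetyl-5,6-dimethyl-5-(trimethylsilyloxy)-6-[(3E,7E)-4,8,12-trimethyltrideca-3,7,11-trien-1-yl]cyclohex-2-en-1-yl]propyl decanoate | CCCCCCCCCC(=O)OCCC[C@@H]1C(C(C)=O)=CC[C@](C)(O[Si](C)(C)C)[C@]1(C)CC/C=C(\C)CC/C=C(\C)CCC=C(C)C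
F5 | step 9 | vinyl oxirane, 3-[(1S,5S,6S)-5,6-dimethyl-2-(2-methyloxiran-2-yl)-5-(trimethylsilyloxy)-6-[(3E,7E)-4,8,12-trimethyltrideca-3,7,11-trien-1-yl]cyclohex-2-en-1-yl]propyl decanoate (epoxide epimers) | CCCCCCCCCC(=O)OCCC[C@@H]1C(C2(C)CO2)=CC[C@](C)(O[Si](C)(C)C)[C@@]1(C)CC/C=C(\C)CC/C=C(\C)CCC=C(C)C
F6 | step 9 | β,γ-unsaturated aldehyde, 3-[(1R,5S,6S)-5,6-dimethyl-2-(1-oxopropan-2-yl)-5-(trimethylsilyloxy)-6-[(3E,7E)-4,8,12-trimethyltrideca-3,7,11-trien-1-yl]cyclohex-2-en-1-yl]propyl decanoate (side-chain epimers) | CCCCCCCCCC(=O)OCCC[C@@H]1C(C(C)C=O)=CC[C@](C)(O[Si](C)(C)C)[C@@]1(C)CC/C=C(\C)CC/C=C(\C)CCC=C(C)C
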